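## Analysis of the target

The target is a biflavonoid. C3 of a naringenin-type flavanone (ring A and ring C form the 5,7-dihydroxychroman-4-one, ring B is the 4-hydroxyphenyl group at C2) is bonded to C3' of apigenin, the carbon ortho to the 4'-hydroxyl of the flavone's aryl ring (called the linker ring below). There are two adjacent stereocentres, C2 (R) and C3 (S). They are trans: H2 and H3 are anti and both aryl groups are equatorial on ring C. C3 is alpha to the C4 ketone and benzylic, so it epimerises easily and equilibration delivers the trans arrangement. C2 is a benzylic ether carbon para to a phenol and beta to the ketone, so ring C can open by beta-elimination or through a para-quinone methide, and that would erase the absolute configuration. Six free phenols make the compound sensitive to oxidants and base. The hard parts are the bond between two complete flavonoid units at a hindered sp3 carbon with no functional handle on either side, and absolute control at the labile C2. The strategy rests on one feature: C3 and C2 are the alpha and beta carbons of a 4-hydroxychalcone, and C3' is ortho to a phenol. These are the carbons that carry spin in the two phenoxyl radicals, and after coupling at the alpha carbon, C2 becomes the exocyclic carbon of a para-quinone methide within reach of the ring A hydroxyl.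

## Retrosynthetic reasoning

**13 to 12.** The four O–benzyl bonds on the two ring A units are cut last. Benzyl ethers come off by neutral hydrogenolysis, so neither C2 (ring opening) nor C3 (epimerisation beyond trans) is put at risk at the end. The forward step has to cleave four ethers without breaking the benzylic C2–O1 bond or saturating the chromone.

**12 to 6 and 8.** The C3–C3' bond and the O1–C2 bond are cut together. Both bonds end on the two alkene carbons of chalcone 6, and cutting them returns two ordinary flavonoid halves that need no halogen, boron or carbonyl handle: the reacting sites are C–H bonds. Cutting C2–C3 or C4–C4a instead would require the linker ring of 8 to be functionalised and homologated first. The forward reaction has to oxidise both phenols, couple the alpha carbon of 6 with C3' of 8 (adduct 9, then quinone methide 10), and close ring C with absolute control at C2 and trans geometry at C3. The five-membered isomer 11 must be drained back through 10.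

**8 to 6.** Flavone 8 differs from chalcone 6 only by the O1–C2 bond and two hydrogens. It is therefore traced back to 6 through flavanone 7 by an oxidative cyclisation. One compound becomes the source of both coupling partners, and no separate aroyl building block is needed.

**6 to 5.** The free 4-hydroxyl of 6 is masked as an acetal in 5. The mask is needed only for the aldol step, and it is chosen to come off under conditions that leave the benzyl ethers and the enone alone.

**5 to 2 and 4.** The enone double bond is cut as an aldol condensation between methyl ketone 2 and aldehyde 4. This reliably gives the E alkene and joins ring A to ring B in one step.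

**2 to 1, and 4 to 3.** Only O–alkyl bonds are cut. In 1 the hydroxyl chelated to the acetyl group is the least reactive, which lets two of the three be benzylated. In 3 the phenol is capped so that the aldehyde stays electrophilic under base.

## Alternatives that were turned down

**Alternative 1: hetero-Diels–Alder dihydropyranone, ring A added afterwards.**
- Disconnection: ring C is built first, at C2–C3 and at the bond from O1 to the future C8a.
- Forward key step: an aryl aldehyde carrying ring B and a 1-methoxy-3-silyloxy diene whose terminal carbon already bears the whole linker aryl unit are combined under a chiral (salen)CrCl complex (trivalent chromium). Acid work-up and equilibration at C3 should give the trans dihydropyranone A1.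
- For: this catalyst class is a dependable way to fix an oxygen-bearing benzylic centre, and the C2 configuration would not depend on any reversible event. On predictability of absolute control it is stronger than the chosen route.
- Against: the diene is substituted at its reacting terminus and carries a Lewis-basic chromone, both of which slow the cycloaddition. Making it requires a homologated, functionalised flavone. The decisive cost is that a 5,7-dioxygenated benzene ring must then be built onto the enol ether of A1 by acylation, cyclisation and aromatisation, under conditions that invite beta-elimination at C2.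
- Comparison: the chosen route takes ring A intact from 1 and needs seven steps, against well over twice as many here. What it gives up is the precedent for the stereo-determining step.

**Alternative 2: Friedel–Crafts closure of ring C at C4–C4a.**
- Disconnection: the acyl–aryl bond C4–C4a.
- Forward key step: a 2,3-diaryl-3-aryloxypropanoic acid with both stereocentres in place is activated with trifluoroacetic anhydride, and the phloroglucinol diether ring acylates itself to give A2.
- For: the closure is classical chromanone chemistry on a strongly activated ring whose two ortho positions are equivalent. Every step has precedent, and the stereocentres can be set earlier by stoichiometric control. On step-by-step certainty it is stronger than the chosen route.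
- Against: the acid needs a stereodefined benzylic aryl ether at a carbon bearing a para-oxygenated aryl group. That forces the deactivating carbonate on the 4'-oxygen, and etherification there competes with elimination and ionisation. The activated alpha-aryl acid can epimerise via the ketene or expel the aryloxide, which destroys C2. The linker aryl must be carried through a long linear sequence.
- Comparison: the chosen route offers a far shorter sequence from unfunctionalised flavonoids, at the price of one unprecedented step.

**Alternative 3: alkoxy ortho-quinone methide cycloaddition with a stilbene.**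
- Disconnection: C3–C4 and O1–C2.
- Forward key step: a chiral N-triflyl phosphoramide ionises a ring A salicylaldehyde acetal to an alkoxy ortho-quinone methide, which adds across an E-stilbene made of ring B and the linker ring. The product is the 4-methoxyflavan hexabenzyl ether A3.
- For: it is convergent, ring A is used intact, and a suprafacial addition turns the E geometry directly into the trans relation of C2 and C3. On relative stereocontrol it is at least as good as the chosen route.
- Against: both stilbene ends are oxygenated aryl groups, so the orientation that puts ring B at C2 is not secured. The chromone carbonyl competes for the acid. A3 has the wrong oxidation level at C4, and the ether must be hydrolysed and oxidised on an ionisation-prone 4-alkoxyflavan. The stilbene again needs a flavone functionalised at C3'.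
- Comparison: the chosen route has the C4 ketone from the start, needs no functionalised flavone and about half the steps.

Key step: step 6

Assumption: the sense of induction of the chiral phosphoric acid at C2 cannot be predicted with confidence; the route is written for the catalyst enantiomer that gives the (2R,3S) product.

## Route

Step 1
Reactants: 1 2,4,6-trihydroxyacetophenone
Product: 2 1-[2,4-bis(benzyloxy)-6-hydroxyphenyl]ethan-1-one
Conditions: BnBr (2.1 equiv), K2CO3 (2.2 equiv), DMF, 0 °C to rt
Reagents that add atoms: benzyl bromide, BrCc1ccccc1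
Why: Williamson ether synthesis; after the first two alkylations the remaining hydroxyl is held in a hydrogen bond to the acetyl carbonyl and is much less nucleophilic, so two equivalents of halide should stop at the diether.

Step 2
Reactants: 3 4-hydroxybenzaldehyde
Product: 4 4-(methoxymethoxy)benzaldehyde
Conditions: MOMCl, i-Pr2NEt, CH2Cl2, 0 °C to rt
Reagents that add atoms: chloromethyl methyl ether, COCCl
Why: O-alkylation of a phenol with an alpha-chloro ether; the acetal prevents phenoxide formation, which would deactivate the aldehyde in the aldol step.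

Step 3
Reactants: 2 1-[2,4-bis(benzyloxy)-6-hydroxyphenyl]ethan-1-one; 4 4-(methoxymethoxy)benzaldehyde
Product: 5 (E)-1-[2,4-bis(benzyloxy)-6-hydroxyphenyl]-3-[4-(methoxymethoxy)phenyl]prop-2-en-1-one
Conditions: KOH (50% aq.), EtOH, rt; then cold 1 M HCl to pH 5
Reagents that add atoms: none
Why: Claisen–Schmidt condensation; the aldehyde cannot enolise, dehydration is driven by conjugation and the E alkene is the thermodynamic product, while benzyl and MOM ethers are stable to base.

Step 4
Reactants: 5 (E)-1-[2,4-bis(benzyloxy)-6-hydroxyphenyl]-3-[4-(methoxymethoxy)phenyl]prop-2-en-1-one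
Product: 6 (E)-1-[2,4-bis(benzyloxy)-6-hydroxyphenyl]-3-(4-hydroxyphenyl)prop-2-en-1-one
Conditions: 3 M HCl (aq.), MeOH–THF, 45 °C
Reagents that add atoms: none
Why: Acid-catalysed acetal exchange with methanol removes the MOM group; aryl benzyl ethers are stable to dilute acid, and the chelated enone closes to the flavanone only slowly at this temperature.

Step 5
Reactants: 6 (E)-1-[2,4-bis(benzyloxy)-6-hydroxyphenyl]-3-(4-hydroxyphenyl)prop-2-en-1-one
Product: 8 5,7-bis(benzyloxy)-2-(4-hydroxyphenyl)-4H-chromen-4-one, via 5,7-bis(benzyloxy)-4'-hydroxyflavanone 7 (not isolated)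
Conditions: I2 (10 mol%), DMSO, 120 °C
Reagents that add atoms: none
Why: Iodine-catalysed oxidative cyclisation of a 2'-hydroxychalcone: 6-endo oxa-Michael closure to 7, then iodine-mediated dehydrogenation across C2–C3 with DMSO as terminal oxidant; the free 4-hydroxyl is tolerated and the catalytic iodine loading limits ring iodination and ether cleavage. About three quarters of 6 is taken into this step and the rest is kept for step 6.

Step 6
Reactants: 6 (E)-1-[2,4-bis(benzyloxy)-6-hydroxyphenyl]-3-(4-hydroxyphenyl)prop-2-en-1-one; 8 5,7-bis(benzyloxy)-2-(4-hydroxyphenyl)-4H-chromen-4-one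
Product: 12 (2R,3S)-5,7-bis(benzyloxy)-3-{5-[5,7-bis(benzyloxy)-4-oxo-4H-chromen-2-yl]-2-hydroxyphenyl}-2-(4-hydroxyphenyl)chroman-4-one, via dienone quinone methide adduct 9 (not isolated), via para-quinone methide 10 (not isolated), via dihydrobenzofuran isomer 11 (not isolated)
Conditions: 8 (3 equiv), Ag2O (1.1 equiv, monovalent silver), CH2Cl2–acetone, rt, dark, slow addition of 6; filter through Celite; then 3,3'-bis(2,4,6-triisopropylphenyl)-1,1'-binaphthyl-2,2'-diyl hydrogen phosphate (10 mol%, the enantiomer that furnishes the drawn configuration), 4 Å MS, CH2Cl2, rt to 40 °C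
Reagents that add atoms: none
Why: Proposed new method: Ag2O (monovalent silver) takes one electron and one proton from each phenol; the radical of 6 has high spin density at the carbon alpha to the ketone and the radical of 8 at C3', so C–C coupling at these sites gives 9, whose dienone ring re-aromatises to the para-quinone methide 10 with the future C2 as its exocyclic carbon. The closest known reactions are the Ag2O-mediated 8–5 dimerisation of para-hydroxycinnamates to phenylcoumarans and chiral phosphoric acid-catalysed 1,6-additions of oxygen nucleophiles to para-quinone methides; a cross-coupling of a chalcone with a flavone followed by an enantioselective six-membered closure is without precedent. Ring C closes by 6-exo-trig oxa-1,6-addition of the ring A hydroxyl to the exocyclic carbon of 10, which restores aromatic ring B. The kinetically easier 5-exo-trig closure by the linker phenol gives 11 during the silver stage, but 11 is a para-hydroxybenzyl aryl ether that the acid should reopen to 10, whereas the chromanone, with trans-diequatorial aryl groups and its ring oxygen conjugated to the ketone, is expected to be the more stable isomer and to accumulate. Silver is filtered off before the acid is added because Ag2O would convert the phosphoric acid into its silver salt. C2 is controlled by the chiral phosphoric acid, which holds the quinone methide oxygen and the attacking hydroxyl in one hydrogen-bonded ion pair and leaves one face of the exocyclic carbon open; C3, alpha to the ketone and benzylic, epimerises through the enol under the same acid and settles trans to the C2 aryl group, so the racemic C3 of 10 is corrected. Cross-coupling has to win over homo-coupling, which slow addition of 6 to an excess of 8 should secure: the radical of 8 has no reactive side-chain carbon, dimerises slowly and persists, while the radical of 6 is kept scarce. Site selectivity rests on the spin distribution of the two radicals, and ring-size selectivity on the free 4-hydroxyl of ring B, which keeps both closures reversible through 10.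

Step 7
Reactants: 12 (2R,3S)-5,7-bis(benzyloxy)-3-{5-[5,7-bis(benzyloxy)-4-oxo-4H-chromen-2-yl]-2-hydroxyphenyl}-2-(4-hydroxyphenyl)chroman-4-one
Product: 13 (2R,3S)-3-[5-(5,7-dihydroxy-4-oxo-4H-chromen-2-yl)-2-hydroxyphenyl]-5,7-dihydroxy-2-(4-hydroxyphenyl)-2,3-dihydro-4H-chromen-4-one
Conditions: H2 (1 atm), 10% Pd/C, EtOAc–MeOH, rt
Reagents that add atoms: none
Why: Catalytic hydrogenolysis of four aryl benzyl ethers under neutral conditions; with no acid or base present ring C cannot open at C2 and C3 stays trans, and the chromone double bond and aryl ketones are reduced far more slowly than benzyl ethers are cleaved.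

## Compound list

1 | 2,4,6-trihydroxyacetophenone | CC(=O)c1c(O)cc(O)cc1O | starting material
2 | 1-[2,4-bis(benzyloxy)-6-hydroxyphenyl]ethan-1-one | CC(=O)c1c(O)cc(OCc2ccccc2)cc1OCc1ccccc1 | intermediate
3 | 4-hydroxybenzaldehyde | O=Cc1ccc(O)cc1 | starting material
4 | 4-(methoxymethoxy)benzaldehyde | COCOc1ccc(C=O)cc1 | intermediate
5 | (E)-1-[2,4-bis(benzyloxy)-6-hydroxyphenyl]-3-[4-(methoxymethoxy)phenyl]prop-2-en-1-one | O=C(/C=C/c1ccc(OCOC)cc1)c1c(O)cc(OCc2ccccc2)cc1OCc1ccccc1 | intermediate
6 | (E)-1-[2,4-bis(benzyloxy)-6-hydroxyphenyl]-3-(4-hydroxyphenyl)prop-2-en-1-one | O=C(/C=C/c1ccc(O)cc1)c1c(O)cc(OCc2ccccc2)cc1OCc1ccccc1 | intermediate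
7 | racemic 5,7-bis(benzyloxy)-2-(4-hydroxyphenyl)chroman-4-one (not isolated) | O=C1CC(c2ccc(O)cc2)Oc2cc(OCc3ccccc3)cc(OCc3ccccc3)c12 | intermediate
8 | 5,7-bis(benzyloxy)-2-(4-hydroxyphenyl)-4H-chromen-4-one (apigenin 5,7-dibenzyl ether) | O=c1cc(-c2ccc(O)cc2)oc2cc(OCc3ccccc3)cc(OCc3ccccc3)c12 | intermediate
9 | 4-{2-[5-(5,7-bis(benzyloxy)-4-oxo-4H-chromen-2-yl)-2-oxocyclohexa-3,5-dien-1-yl]-3-[2,4-bis(benzyloxy)-6-hydroxyphenyl]-3-oxopropylidene}cyclohexa-2,5-dien-1-one, mixture of stereoisomers (not isolated) | O=C1C=CC(=CC(C(=O)c2c(O)cc(OCc3ccccc3)cc2OCc2ccccc2)C2C=C(c3cc(=O)c4c(OCc5ccccc5)cc(OCc5ccccc5)cc4o3)C=CC2=O)C=C1 | intermediate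
10 | 4-{2-[5-(5,7-bis(benzyloxy)-4-oxo-4H-chromen-2-yl)-2-hydroxyphenyl]-3-[2,4-bis(benzyloxy)-6-hydroxyphenyl]-3-oxopropylidene}cyclohexa-2,5-dien-1-one, racemic (not isolated) | O=C1C=CC(=CC(C(=O)c2c(O)cc(OCc3ccccc3)cc2OCc2ccccc2)c2cc(-c3cc(=O)c4c(OCc5ccccc5)cc(OCc5ccccc5)cc4o3)ccc2O)C=C1 | intermediate
11 | 5,7-bis(benzyloxy)-2-{3-[2,4-bis(benzyloxy)-6-hydroxybenzoyl]-2-(4-hydroxyphenyl)-2,3-dihydro-1-benzofuran-5-yl}-4H-chromen-4-one, racemic (not isolated) | O=C(C1C(c2ccc(O)cc2)Oc2ccc(-c3cc(=O)c4c(OCc5ccccc5)cc(OCc5ccccc5)cc4o3)cc21)c1c(O)cc(OCc2ccccc2)cc1OCc1ccccc1 | intermediate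
12 | (2R,3S)-5,7-bis(benzyloxy)-3-{5-[5,7-bis(benzyloxy)-4-oxo-4H-chromen-2-yl]-2-hydroxyphenyl}-2-(4-hydroxyphenyl)chroman-4-one | O=C1c2c(OCc3ccccc3)cc(OCc3ccccc3)cc2O[C@@H](c2ccc(O)cc2)[C@@H]1c1cc(-c2cc(=O)c3c(OCc4ccccc4)cc(OCc4ccccc4)cc3o2)ccc1O | intermediate
13 | (2R,3S)-3-[5-(5,7-dihydroxy-4-oxo-4H-chromen-2-yl)-2-hydroxyphenyl]-5,7-dihydroxy-2-(4-hydroxyphenyl)-2,3-dihydro-4H-chromen-4-one | O=C1c2c(O)cc(O)cc2O[C@@H](c2ccc(O)cc2)[C@@H]1c1cc(-c2cc(=O)c3c(O)cc(O)cc3o2)ccc1O | target

## Step count and uncertain steps

Total: 7 steps. Longest linear sequence: 6 steps (steps 1, 3, 4, 5, 6 and 7); step 2 is a one-step side branch.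

**Step 6 (key step).**
- What may go wrong: homo-coupling of the chalcone-derived radical, or carbon–oxygen coupling, may outrun the cross C–C coupling. Closure may stop at the five-membered ether without reopening. Uncatalysed closure, or reversible opening of ring C, may erode the facial selectivity at C2. The free phenols of the product may be oxidised further.
- Fallback (known chemistry, from 2, rejoining at 13):
  - The hydroxyl of 2 is capped (MOMCl, NaH, DMF) to give 1-[2,4-bis(benzyloxy)-6-(methoxymethoxy)phenyl]ethan-1-one F1.
  - A second portion of 2 is condensed with commercial 4-(benzyloxy)-3-bromobenzaldehyde (KOH, EtOH) to (E)-1-[2,4-bis(benzyloxy)-6-hydroxyphenyl]-3-[4-(benzyloxy)-3-bromophenyl]prop-2-en-1-one F2. This is cyclised (I2 cat., DMSO, 120 °C) to 5,7-bis(benzyloxy)-2-[4-(benzyloxy)-3-bromophenyl]-4H-chromen-4-one F3.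
  - Ketone alpha-arylation of F1 with F3 (Pd2(dba)3, zerovalent palladium, with 4,5-bis(diphenylphosphino)-9,9-dimethylxanthene, K3PO4, toluene, 80 °C) gives the deoxybenzoin 1-[2,4-bis(benzyloxy)-6-(methoxymethoxy)phenyl]-2-{2-(benzyloxy)-5-[5,7-bis(benzyloxy)-4-oxo-4H-chromen-2-yl]phenyl}ethan-1-one F4.
  - Acidic methanolysis (HCl, MeOH–THF) frees the ring A hydroxyl to give 1-[2,4-bis(benzyloxy)-6-hydroxyphenyl]-2-{2-(benzyloxy)-5-[5,7-bis(benzyloxy)-4-oxo-4H-chromen-2-yl]phenyl}ethan-1-one F5.
  - Condensation of F5 with commercial 4-(benzyloxy)benzaldehyde (piperidine, EtOH, reflux; Knoevenagel condensation then oxa-Michael closure, with C3 equilibrating trans) should give racemic trans-5,7-bis(benzyloxy)-2-[4-(benzyloxy)phenyl]-3-{2-(benzyloxy)-5-[5,7-bis(benzyloxy)-4-oxo-4H-chromen-2-yl]phenyl}chroman-4-one F6.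
  - Preparative HPLC on a chiral stationary phase separates (2R,3S)-5,7-bis(benzyloxy)-2-[4-(benzyloxy)phenyl]-3-{2-(benzyloxy)-5-[5,7-bis(benzyloxy)-4-oxo-4H-chromen-2-yl]phenyl}chroman-4-one F7, and hydrogenolysis (H2, Pd/C) of F7 gives 13.

**Step 5.**
- What may go wrong: HI formed in the flask may cleave the peri benzyl ether next to the carbonyl, and the free phenol ring may be iodinated.
- Fallback (Baker–Venkataraman synthesis, from 2, rejoining at 8):
  - Ketone 2 is acylated with commercial 4-(allyloxy)benzoyl chloride (pyridine) to 2-acetyl-3,5-bis(benzyloxy)phenyl 4-(allyloxy)benzoate F8.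
  - KOH in pyridine at 50 °C shifts the aroyl group to carbon, giving 1-[2,4-bis(benzyloxy)-6-hydroxyphenyl]-3-[4-(allyloxy)phenyl]propane-1,3-dione F9.
  - Brief cyclodehydration (cat. H2SO4, AcOH, 90 °C) gives 2-[4-(allyloxy)phenyl]-5,7-bis(benzyloxy)-4H-chromen-4-one F10.
  - Deallylation (Pd(PPh3)4, zerovalent palladium, morpholine, THF) gives 8.

**Step 7.**
- What may go wrong: over-reduction (hydrogenolysis of the benzylic C2–O1 bond, saturation of the chromone double bond), or incomplete cleavage of the hindered ethers next to the carbonyls.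
- Fallback (from 12 to 13): Lewis-acid dealkylation with a cation scavenger (BCl3, pentamethylbenzene, CH2Cl2, −78 °C), which avoids hydrogen and metal altogether. This fallback makes no new compound (F0).

**Step 1.**
- What may go wrong: alkylation may run on to the triether, and the electron-rich ring may be benzylated at carbon, leaving a mixture that is hard to separate.
- Fallback (from 1, rejoining at 2): exhaustive benzylation (excess BnBr, K2CO3, DMF, 80 °C) gives 1-[2,4,6-tris(benzyloxy)phenyl]ethan-1-one F11. Chelation-directed cleavage of one ortho ether of F11 (MgBr2·OEt2, toluene–Et2O, reflux) then gives 2.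

## Further compounds

F1 | step 6 | 1-[2,4-bis(benzyloxy)-6-(methoxymethoxy)phenyl]ethan-1-one | CC(=O)c1c(OCOC)cc(OCc2ccccc2)cc1OCc1ccccc1
F2 | step 6 | (E)-1-[2,4-bis(benzyloxy)-6-hydroxyphenyl]-3-[4-(benzyloxy)-3-bromophenyl]prop-2-en-1-one | O=C(/C=C/c1ccc(OCc2ccccc2)c(Br)c1)c1c(O)cc(OCc2ccccc2)cc1OCc1ccccc1
F3 | step 6 | 5,7-bis(benzyloxy)-2-[4-(benzyloxy)-3-bromophenyl]-4H-chromen-4-one | O=c1cc(-c2ccc(OCc3ccccc3)c(Br)c2)oc2cc(OCc3ccccc3)cc(OCc3ccccc3)c12
F4 | step 6 | 1-[2,4-bis(benzyloxy)-6-(methoxymethoxy)phenyl]-2-{2-(benzyloxy)-5-[5,7-bis(benzyloxy)-4-oxo-4H-chromen-2-yl]phenyl}ethan-1-one | O=C(Cc1cc(-c2cc(=O)c3c(OCc4ccccc4)cc(OCc4ccccc4)cc3o2)ccc1OCc1ccccc1)c1c(OCOC)cc(OCc2ccccc2)cc1OCc1ccccc1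
F5 | step 6 | 1-[2,4-bis(benzyloxy)-6-hydroxyphenyl]-2-{2-(benzyloxy)-5-[5,7-bis(benzyloxy)-4-oxo-4H-chromen-2-yl]phenyl}ethan-1-one | O=C(Cc1cc(-c2cc(=O)c3c(OCc4ccccc4)cc(OCc4ccccc4)cc3o2)ccc1OCc1ccccc1)c1c(O)cc(OCc2ccccc2)cc1OCc1ccccc1
F6 | step 6 | racemic trans-5,7-bis(benzyloxy)-2-[4-(benzyloxy)phenyl]-3-{2-(benzyloxy)-5-[5,7-bis(benzyloxy)-4-oxo-4H-chromen-2-yl]phenyl}chroman-4-one | O=C1c2c(OCc3ccccc3)cc(OCc3ccccc3)cc2OC(c2ccc(OCc3ccccc3)cc2)C1c1cc(-c2cc(=O)c3c(OCc4ccccc4)cc(OCc4ccccc4)cc3o2)ccc1OCc1ccccc1
F7 | step 6 | (2R,3S)-5,7-bis(benzyloxy)-2-[4-(benzyloxy)phenyl]-3-{2-(benzyloxy)-5-[5,7-bis(benzyloxy)-4-oxo-4H-chromen-2-yl]phenyl}chroman-4-one | O=C1c2c(OCc3ccccc3)cc(OCc3ccccc3)cc2O[C@@H](c2ccc(OCc3ccccc3)cc2)[C@@H]1c1cc(-c2cc(=O)c3c(OCc4ccccc4)cc(OCc4ccccc4)cc3o2)ccc1OCc1ccccc1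
F8 | step 5 | 2-acetyl-3,5-bis(benzyloxy)phenyl 4-(allyloxy)benzoate | CC(=O)c1c(OC(=O)c2ccc(OCC=C)cc2)cc(OCc2ccccc2)cc1OCc1ccccc1
F9 | step 5 | 1-[2,4-bis(benzyloxy)-6-hydroxyphenyl]-3-[4-(allyloxy)phenyl]propane-1,3-dione | O=C(CC(=O)c1ccc(OCC=C)cc1)c1c(O)cc(OCc2ccccc2)cc1OCc1ccccc1
F10 | step 5 | 2-[4-(allyloxy)phenyl]-5,7-bis(benzyloxy)-4H-chromen-4-one | O=c1cc(-c2ccc(OCC=C)cc2)oc2cc(OCc3ccccc3)cc(OCc3ccccc3)c12
F0 | step 7 | none | none
F11 | step 1 | 1-[2,4,6-tris(benzyloxy)phenyl]ethan-1-one | CC(=O)c1c(OCc2ccccc2)cc(OCc2ccccc2)cc1OCc1ccccc1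
A1 | alternative 1 | (2R,3S)-2-[4-(benzyloxy)phenyl]-3-{2-(benzyloxy)-5-[5,7-bis(benzyloxy)-4-oxo-4H-chromen-2-yl]phenyl}-2,3-dihydro-4H-pyran-4-one | O=C1C=CO[C@@H](c2ccc(OCc3ccccc3)cc2)[C@@H]1c1cc(-c2cc(=O)c3c(OCc4ccccc4)cc(OCc4ccccc4)cc3o2)ccc1OCc1ccccc1
A2 | alternative 2 | benzyl 4-[(2R,3S)-5,7-bis(benzyloxy)-3-{2-(benzyloxy)-5-[5,7-bis(benzyloxy)-4-oxo-4H-chromen-2-yl]phenyl}-4-oxochroman-2-yl]phenyl carbonate | O=C1c2c(OCc3ccccc3)cc(OCc3ccccc3)cc2O[C@@H](c2ccc(OC(=O)OCc3ccccc3)cc2)[C@@H]1c1cc(-c2cc(=O)c3c(OCc4ccccc4)cc(OCc4ccccc4)cc3o2)ccc1OCc1ccccc1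
A3 | alternative 3 | 5,7-bis(benzyloxy)-2-[4-(benzyloxy)phenyl]-3-{2-(benzyloxy)-5-[5,7-bis(benzyloxy)-4-oxo-4H-chromen-2-yl]phenyl}-4-methoxychromane with the C2 and C3 configuration of the target, either C4 epimer | COC1c2c(OCc3ccccc3)cc(OCc3ccccc3)cc2O[C@@H](c2ccc(OCc3ccccc3)cc2)[C@@H]1c1cc(-c2cc(=O)c3c(OCc4ccccc4)cc(OCc4ccccc4)cc3o2)ccc1OCc1ccccc1
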